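However D is fed, the charge stays the same, so a share of it can be counted as turnovers per end. The average length is G over chains begun. If each E begins one chain, it is the G share times the D charged per E, the dose per end, 208 in both dawn and winter. The two flasks differ in feed time, so the dispute is over the G share.

D is fed into a stirred solution of E and Z. In the proposed steps, D and E give a living end J and a first G, J adds further D as G, Z turns J into Q, D goes to L by itself, and E and G give X.

| flask | D | Z | E | remark | time |
|---|---|---|---|---|---|
| north-west | 0.25 mM (fed, over 1.0 min) | 0.0050 mM | 2.4 µM | run made earlier |  |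
| north-east | 1 mM (fed, over 1.0 min) | 0.0050 mM | 2.4 µM | run made earlier |  |
| south | 0.50 mM (fed, over 1.0 min) | 0.0050 mM | 1.2 µM | run made earlier |  |
| dawn | 0.50 mM (fed, over 1.0 min) | 0.00500 mM | 2.4 µM |  | 2.0 min |
| winter | 0.50 mM (fed, over 0.30 min) | 0.00500 mM | 2.4 µM |  | 2.0 min |

| run | time / s | G / % | D / % |
|---|---|---|---|
| north-west | 10.0 | 0.7 | 11.9 |
| north-west | 20.0 | 1.0 | 18.4 |
| north-west | 40.0 | 6.6 | 21.4 |
| north-west | 90.0 | 14.8 | 3.7 |
| north-east | 10.0 | 0.8 | 12.7 |
| north-east | 20.0 | 2.8 | 17.1 |
| north-east | 40.0 | 9.9 | 20.0 |
| north-east | 90.0 | 18.2 | 3.5 |
| south | 25.0 | 1.3 | 19.7 |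
| south | 50.0 | 6.6 | 23.4 |
| south | 80.0 | 8.9 | 7.3 |
| south | 90.0 | 10.3 | 4.0 |

(readings scatter by 0.5 percentage points)

- the average divides the monomer in chains by the number of chains begun, living and dead together
- steps that have been proposed: J + Z -> Q; D + E -> J + G; E + G -> X; D -> L; D + J -> G + J
- the earlier runs do not show the number of chains; that part of a forecast is a guess
- percentages count the whole charge, also what has not yet gone in

1. which of the two ends with the longer chains by the average number of monomer units in a chain (chains begun, living or dead) ("neither" if they lie within 10 %) (dawn / winter / neither)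
2. average number of monomer units in a chain (chains begun, living or dead) at the end, dawn
3. average number of monomer units in a chain (chains begun, living or dead) at the end, winter

The first chemist holds that feed time is beside the point. In this view D goes to L at first order and to G at pseudo-first-order for a given J, so the split does not ask how D arrives. The readings at 90.0 s seem to agree: north-west has 14.8 % in G and north-east 18.2 %, at 4.00 times the charge. Their mean, 16.5 %, times the dose per end gives 34.4 for either flask, so this view says neither.

The second chemist made the forecast. Z stands at 2.08 per E, so ends can be lost as the clock runs, and south, with half the E of the north runs and a charge between theirs, reaches 10.3 % in G at 90.0 s. G thus follows the ends present, and in winter “monomer meets younger ends”. The forecast names winter, with 36 for dawn (range 31 to 42) and 41 for winter (range 34 to 49). Over the dose per end these are G shares of 17.3 % and 19.7 %, with the number of chains a guess because the earlier runs do not show it.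

The simulation gives 37.9 for dawn and 49.0 for winter, so winter ends longer, and above the forecast's 41.

J + Z → Q (k = 7300 M⁻¹ s⁻¹); D + E → J + G (k = 660 M⁻¹ s⁻¹); E + G → X (k = 26.0 M⁻¹ s⁻¹); D → L (k = 0.0600 s⁻¹); D + J → G + J, rate k5*[J]*[D] (k = 15000 M⁻¹ s⁻¹) At the end winter holds 23.1 % in G and keeps 1.1 % of its E, and the G share times the dose per end, taken over the E that has reacted, gives 48.6. The first view, a G share that stays put, comes nearer where the feed time stays and the charge moves: the neighbour of dawn charged with 0.30 mM, at 125 D per E, holds 16.3 % in G against dawn's 17.9 %, a gap smaller than the one between winter and dawn, keeps 5.8 % of its E, and ends at 21.9.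

The earlier runs and the new flask were generated by integration with made-up constants; noise was put on by code.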